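The route disconnects the C5–C4 bond of the 6-oxabicyclo[3.2.1]octane. The feature exploited is C5, the fully substituted ether bridgehead (bonded to O6, a methyl group, C8 and C4), which lies two carbons from the carbonyl-level C2. In one operation, hydrogen atom transfer to an exocyclic enol ether makes the C5 methyl group and a tertiary α-oxy radical, which closes the cyclohexanone ring (C1, C2, C3, C4, C5, C8) onto the existing oxolane ring (C1, C7, O6, C5, C8) and sets C5. The precursor is a 2-methylideneoxolane carrying methyl and acryloyl on C1 and, trans to the acryloyl group, a ketal-protected 3-oxobutyl chain on C8.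

Key step: step 14

Assumption: the lipase in step 3 acetylates the enantiotopic hydroxymethyl group of diol 4 that gives the (R)-monoacetate 5; an enzyme with the opposite preference gives the same (R)-monoacetate when run in the hydrolytic direction on the diacetate.

Remarks: C1–C8 are the atom numbers of the bicyclic core of the target. The descriptor of the quaternary carbon changes between R and S from 5 to 10 only because substituent priorities change. Compounds 10, 11, 14, 15 and 16 are carried as both epimers at the allylic oxygen-bearing carbon, which becomes the C2 carbonyl in step 13.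

Step 1
Reactants: 1 diethyl methylmalonate; 2 allyl bromide
Product: 3 diethyl 2-methyl-2-(prop-2-en-1-yl)propanedioate
Conditions: NaH, THF, 0 °C to rt
Reagents that add atoms: none
Why: Malonate alkylation (SN2 of the sodium enolate on an allylic bromide) puts the future C8–C5 unit on the carbon that becomes C1, and no stereocentre is formed.

Step 2
Reactants: 3 diethyl 2-methyl-2-(prop-2-en-1-yl)propanedioate
Product: 4 2-methyl-2-(prop-2-en-1-yl)propane-1,3-diol
Conditions: LiAlH4, THF, 0 °C to reflux; aq. NaOH work-up
Reagents that add atoms: none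
Why: Exhaustive hydride reduction of both esters should give the prochiral 1,3-diol, and the isolated alkene is inert to LiAlH4.

Step 3
Reactants: 4 2-methyl-2-(prop-2-en-1-yl)propane-1,3-diol
Product: 5 (2R)-2-(hydroxymethyl)-2-methylpent-4-en-1-yl acetate
Conditions: lipase PS (Burkholderia cepacia), vinyl acetate, MTBE, 25 °C
Reagents that add atoms: vinyl acetate, C=COC(C)=O
Why: Lipase-catalysed transesterification with an irreversible acyl donor (enzymatic desymmetrization of a prochiral diol) should acylate one enantiotopic hydroxymethyl group, so the enzyme sets the quaternary stereocentre that becomes C1; the monoester is used at once and kept from acid and base so that 1,3-acyl migration cannot racemize it.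

Step 4
Reactants: 5 (2R)-2-(hydroxymethyl)-2-methylpent-4-en-1-yl acetate
Product: 7 [(3S)-3-methyl-5-oxooxolan-3-yl]methyl acetate, via lactol 6 (not isolated)
Conditions: O3, CH2Cl2, −78 °C; PPh3, −78 °C to rt; then TEMPO (cat.), PhI(OAc)2, CH2Cl2, rt
Reagents that add atoms: ozone, O=[O+][O-]
Why: Ozonolysis of the terminal alkene should give an aldehyde that closes on the free hydroxymethyl group to the five-membered lactol, and oxoammonium oxidation of the lactol gives the γ-lactone, which fixes the free arm as C7–O6 and leaves the acetoxymethyl arm for C2 without touching the quaternary centre.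

Step 5
Reactants: 7 [(3S)-3-methyl-5-oxooxolan-3-yl]methyl acetate
Product: 8 (4S)-4-(hydroxymethyl)-4-methyloxolan-2-one
Conditions: Candida antarctica lipase B (immobilized), phosphate buffer pH 7, MTBE, 30 °C
Reagents that add atoms: none
Why: Enzymatic ester hydrolysis at neutral pH should remove the primary acetate without alkoxide or methanolysis conditions, under which the freed hydroxymethyl group could exchange with the lactone oxygen through the achiral ring-opened diol and racemize the quaternary centre.

Step 6
Reactants: 8 (4S)-4-(hydroxymethyl)-4-methyloxolan-2-one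
Product: 9 (3R)-3-methyl-5-oxooxolane-3-carbaldehyde
Conditions: Dess–Martin periodinane, CH2Cl2, 0 °C to rt
Reagents that add atoms: none
Why: Dess–Martin oxidation of the primary alcohol, run directly on fresh 8, should give an aldehyde on a quaternary carbon that cannot enolize, and from here on the two oxygenated arms are no longer interconvertible.

Step 7
Reactants: 9 (3R)-3-methyl-5-oxooxolane-3-carbaldehyde
Product: 10 (4R)-4-(1-hydroxyprop-2-en-1-yl)-4-methyloxolan-2-one (both carbinol epimers)
Conditions: vinylmagnesium bromide (1.1 equiv), THF, −78 °C; aq. NH4Cl at −78 °C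
Reagents that add atoms: vinylmagnesium bromide, C=C[Mg]Br
Why: Grignard 1,2-addition should take the aldehyde far faster than the lactone at −78 °C, the cold quench keeps the alkoxide from attacking the lactone, and the new carbinol centre is formed unselectively because it is oxidized away in step 13.

Step 8
Reactants: 10 (4R)-4-(1-hydroxyprop-2-en-1-yl)-4-methyloxolan-2-one
Product: 11 (4R)-4-[1-(tert-butyldimethylsilyloxy)prop-2-en-1-yl]-4-methyloxolan-2-one
Conditions: TBSOTf, 2,6-lutidine, CH2Cl2, −78 to 0 °C
Reagents that add atoms: tert-butyldimethylsilyl trifluoromethanesulfonate, CC(C)(C)[Si](C)(C)OS(=O)(=O)C(F)(F)F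
Why: Silyl triflate silylation of the hindered secondary alcohol masks the future enone carbonyl as a bulky silyl ether that survives enolate chemistry and methylenation and also serves as the large group for step 10.

Step 9
Reactants: 12 2-(2-bromoethyl)-2-methyl-1,3-dioxolane
Product: 13 2-(2-iodoethyl)-2-methyl-1,3-dioxolane
Conditions: NaI, NaHCO3 (trace), acetone, reflux
Reagents that add atoms: sodium iodide, [Na+].[I-]
Why: Finkelstein halide exchange, driven by precipitation of NaBr, gives the iodide, which is the better electrophile for the hindered enolate of step 10.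

Step 10
Reactants: 11 (4R)-4-[1-(tert-butyldimethylsilyloxy)prop-2-en-1-yl]-4-methyloxolan-2-one; 13 2-(2-iodoethyl)-2-methyl-1,3-dioxolane
Product: 14 (3R,4R)-4-[1-(tert-butyldimethylsilyloxy)prop-2-en-1-yl]-4-methyl-3-[2-(2-methyl-1,3-dioxolan-2-yl)ethyl]oxolan-2-one
Conditions: LiN(iPr)2, THF, −78 °C; then 13, DMPU, −78 to −30 °C
Reagents that add atoms: none
Why: Alkylation of the lactone lithium enolate (SN2 on the primary iodide) should occur on the enolate face opposite the bulky silyloxyallyl group on the neighbouring quaternary carbon, the other face being screened only by methyl, which places the chain trans to that group and sets C8 (3R).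

Step 11
Reactants: 14 (3R,4R)-4-[1-(tert-butyldimethylsilyloxy)prop-2-en-1-yl]-4-methyl-3-[2-(2-methyl-1,3-dioxolan-2-yl)ethyl]oxolan-2-one
Product: 15 tert-butyl(dimethyl){1-[(3R,4R)-3-methyl-5-methylidene-4-[2-(2-methyl-1,3-dioxolan-2-yl)ethyl]oxolan-3-yl]prop-2-en-1-yloxy}silane
Conditions: Cp2TiMe2, toluene, 65 °C, dark; filtration through basic alumina
Reagents that add atoms: dimethyltitanocene, C[Ti](C)(C1C=CC=C1)C1C=CC=C1
Why: Petasis methylenation (carbonyl olefination by thermally generated Cp2Ti=CH2) should turn the lactone carbonyl into the exocyclic enol ether under neutral conditions that leave the α-stereocentre, the silyl ether and the ketal untouched.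

Step 12
Reactants: 15 tert-butyl(dimethyl){1-[(3R,4R)-3-methyl-5-methylidene-4-[2-(2-methyl-1,3-dioxolan-2-yl)ethyl]oxolan-3-yl]prop-2-en-1-yloxy}silane
Product: 16 1-[(3R,4R)-3-methyl-5-methylidene-4-[2-(2-methyl-1,3-dioxolan-2-yl)ethyl]oxolan-3-yl]prop-2-en-1-ol
Conditions: Bu4NF, THF, 0 °C to rt; aq. NaHCO3 work-up, no silica
Reagents that add atoms: none
Why: Fluoride cleavage of the silyl ether is basic and therefore compatible with the enol ether, and the alcohol is taken on crude because any acid would add the hydroxyl group across the enol ether to a bicyclic ketal.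

Step 13
Reactants: 16 1-[(3R,4R)-3-methyl-5-methylidene-4-[2-(2-methyl-1,3-dioxolan-2-yl)ethyl]oxolan-3-yl]prop-2-en-1-ol
Product: 17 1-[(3R,4R)-3-methyl-5-methylidene-4-[2-(2-methyl-1,3-dioxolan-2-yl)ethyl]oxolan-3-yl]prop-2-en-1-one
Conditions: SO3·pyridine, DMSO, Et3N, CH2Cl2, 0 °C; used immediately
Reagents that add atoms: none
Why: Parikh–Doering oxidation (activated DMSO under amine buffering) should convert both carbinol epimers into the single vinyl ketone without exposing the enol ether to acid, and the quaternary α-carbon rules out epimerization.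

Step 14
Reactants: 17 1-[(3R,4R)-3-methyl-5-methylidene-4-[2-(2-methyl-1,3-dioxolan-2-yl)ethyl]oxolan-3-yl]prop-2-en-1-one
Product: 18 (1R,5S,8R)-1,5-dimethyl-8-[2-(2-methyl-1,3-dioxolan-2-yl)ethyl]-6-oxabicyclo[3.2.1]octan-2-one
Conditions: Fe(acac)3 (0.3 equiv), PhSiH3 (slow addition), Na2HPO4, degassed EtOH, 60 °C, high dilution
Reagents that add atoms: none
Why: An iron hydride formed from Fe(acac)3 and PhSiH3 should transfer a hydrogen atom to the terminal CH2 of the enol ether (Markovnikov metal-hydride hydrogen atom transfer), creating the C5 methyl group and a tertiary α-oxy radical at C5; this nucleophilic radical adds to C4, the unsubstituted terminus of the vinyl ketone, and the α-keto radical at C3 is reduced to the enolate and protonated by ethanol. The closest known reaction type is the iron-mediated reductive coupling of an electron-rich olefin with an enone (radical conjugate addition), run here within one molecule. The cyclohexanone ring C1–C2–C3–C4–C5–C8 closes in the 6-endo-trig mode, as expected for a 4-oxo-5-hexenyl radical, because 5-exo attack at C3 would leave an unstabilized primary radical. C5 is the only new stereocentre and is controlled by the tether: the planar radical can reach C4 only on the oxolane face that carries the acyl arm of C1, so C5–C4 forms cis to C1–C2 and the methyl group takes the other face. The step needs hydrogen atom transfer to the enol ether and not to the enone, which the match between the electrophilic hydrogen donor and the electron-rich 1,1-disubstituted alkene secures; the ketal chain offers no second alkene, and Na2HPO4 keeps the enol ether from isomerizing or solvolysing.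

Step 15
Reactants: 18 (1R,5S,8R)-1,5-dimethyl-8-[2-(2-methyl-1,3-dioxolan-2-yl)ethyl]-6-oxabicyclo[3.2.1]octan-2-one
Product: 20 4-[(1R,2R,5S,8R)-2-hydroxy-1,5-dimethyl-6-oxabicyclo[3.2.1]octan-8-yl]butan-2-one, via ketal alcohol 19 (not isolated)
Conditions: NaBH4, MeOH, −20 to 0 °C; then 2 M aq. HCl, THF, rt
Reagents that add atoms: water, O
Why: Borohydride reduction followed by ketal hydrolysis in the same flask: hydride should arrive along the axial trajectory of the chair cyclohexanone, away from the axial C7 methylene on the neighbouring C1, giving the equatorial 2R alcohol, and acidification destroys the remaining borohydride before the dioxolane opens, so the methyl ketone is released only when no hydride is left.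

Step 16
Reactants: 20 4-[(1R,2R,5S,8R)-2-hydroxy-1,5-dimethyl-6-oxabicyclo[3.2.1]octan-8-yl]butan-2-one
Product: 21 ethyl (2E)-5-[(1R,2R,5S,8R)-2-hydroxy-1,5-dimethyl-6-oxabicyclo[3.2.1]octan-8-yl]-3-methylpent-2-enoate
Conditions: ethyl 2-(diisopropoxyphosphoryl)acetate, NaH, THF, 0 °C (anion preformed); then 20, rt to 50 °C; chromatography
Reagents that add atoms: ethyl 2-(diisopropoxyphosphoryl)acetate, CCOC(=O)CP(=O)(OC(C)C)OC(C)C
Why: Horner–Wadsworth–Emmons olefination of the methyl ketone should favour the E enoate, with the ester trans to the longer chain, the bulky diisopropyl phosphonate reinforcing this preference; the minor Z isomer is removed by chromatography and the hindered C2 hydroxyl is a spectator toward the stabilized carbanion.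

Step 17
Reactants: 21 ethyl (2E)-5-[(1R,2R,5S,8R)-2-hydroxy-1,5-dimethyl-6-oxabicyclo[3.2.1]octan-8-yl]-3-methylpent-2-enoate
Product: 22 (1R,2R,5S,8R)-8-[(3E)-5-hydroxy-3-methylpent-3-en-1-yl]-1,5-dimethyl-6-oxabicyclo[3.2.1]octan-2-ol
Conditions: iBu2AlH (3.5 equiv), CH2Cl2, −78 to −20 °C; aq. potassium sodium tartrate
Reagents that add atoms: none
Why: iBu2AlH 1,2-reduction of the α,β-unsaturated ester should give the allylic alcohol without touching the alkene geometry, the excess reagent covering the free hydroxyl group.

Step 18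
Reactants: 22 (1R,2R,5S,8R)-8-[(3E)-5-hydroxy-3-methylpent-3-en-1-yl]-1,5-dimethyl-6-oxabicyclo[3.2.1]octan-2-ol; 23 umbelliferone (7-hydroxy-2H-chromen-2-one)
Product: 24 7-{[(2E)-5-[(1R,2R,5S,8R)-2-hydroxy-1,5-dimethyl-6-oxabicyclo[3.2.1]octan-8-yl]-3-methylpent-2-en-1-yl]oxy}-2H-chromen-2-one (CNP0178104.1)
Conditions: PPh3, DIAD, THF, 0 °C to rt
Reagents that add atoms: none
Why: Mitsunobu etherification should activate only the unhindered primary allylic alcohol, which the acidic phenol displaces by SN2 at CH2, while the secondary C2 alcohol next to a quaternary carbon is too hindered to form the oxyphosphonium salt.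

Compound list
1 | diethyl methylmalonate | CCOC(=O)C(C)C(=O)OCC | starting material
2 | allyl bromide | C=CCBr | starting material
3 | diethyl 2-methyl-2-(prop-2-en-1-yl)propanedioate | CCOC(=O)C(C)(CC=C)C(=O)OCC | intermediate
4 | 2-methyl-2-(prop-2-en-1-yl)propane-1,3-diol | C=CCC(C)(CO)CO | intermediate
5 | (2R)-2-(hydroxymethyl)-2-methylpent-4-en-1-yl acetate | C=CC[C@](COC(C)=O)(C)CO | intermediate
6 | [(3R)-5-hydroxy-3-methyloxolan-3-yl]methyl acetate (lactol, both anomers) | OC1C[C@@](C)(COC(C)=O)CO1 | intermediate (not isolated)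
7 | [(3S)-3-methyl-5-oxooxolan-3-yl]methyl acetate | O=C1C[C@@](C)(COC(C)=O)CO1 | intermediate
8 | (4S)-4-(hydroxymethyl)-4-methyloxolan-2-one | O=C1C[C@@](C)(CO)CO1 | intermediate
9 | (3R)-3-methyl-5-oxooxolane-3-carbaldehyde | O=C1C[C@@](C)(C=O)CO1 | intermediate
10 | (4R)-4-(1-hydroxyprop-2-en-1-yl)-4-methyloxolan-2-one (both carbinol epimers) | O=C1C[C@@](C)(C(O)C=C)CO1 | intermediate
11 | (4R)-4-[1-(tert-butyldimethylsilyloxy)prop-2-en-1-yl]-4-methyloxolan-2-one (both epimers at the silyloxy carbon) | O=C1C[C@@](C)(C(O[Si](C)(C)C(C)(C)C)C=C)CO1 | intermediate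
12 | 2-(2-bromoethyl)-2-methyl-1,3-dioxolane | CC1(CCBr)OCCO1 | starting material
13 | 2-(2-iodoethyl)-2-methyl-1,3-dioxolane | CC1(CCI)OCCO1 | intermediate
14 | (3R,4R)-4-[1-(tert-butyldimethylsilyloxy)prop-2-en-1-yl]-4-methyl-3-[2-(2-methyl-1,3-dioxolan-2-yl)ethyl]oxolan-2-one (chain trans to the silyloxyallyl group) | O=C1OC[C@](C)(C(O[Si](C)(C)C(C)(C)C)C=C)[C@H]1CCC2(C)OCCO2 | intermediate
15 | tert-butyl(dimethyl){1-[(3R,4R)-3-methyl-5-methylidene-4-[2-(2-methyl-1,3-dioxolan-2-yl)ethyl]oxolan-3-yl]prop-2-en-1-yloxy}silane | C=C1OC[C@](C)(C(O[Si](C)(C)C(C)(C)C)C=C)[C@H]1CCC2(C)OCCO2 | intermediate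
16 | 1-[(3R,4R)-3-methyl-5-methylidene-4-[2-(2-methyl-1,3-dioxolan-2-yl)ethyl]oxolan-3-yl]prop-2-en-1-ol | C=C1OC[C@](C)(C(O)C=C)[C@H]1CCC2(C)OCCO2 | intermediate
17 | 1-[(3R,4R)-3-methyl-5-methylidene-4-[2-(2-methyl-1,3-dioxolan-2-yl)ethyl]oxolan-3-yl]prop-2-en-1-one | C=C1OC[C@](C)(C(=O)C=C)[C@H]1CCC2(C)OCCO2 | intermediate (key-step precursor)
18 | (1R,5S,8R)-1,5-dimethyl-8-[2-(2-methyl-1,3-dioxolan-2-yl)ethyl]-6-oxabicyclo[3.2.1]octan-2-one | CC1(OCCO1)CC[C@@H]2[C@]3(C)CO[C@@]2(C)CCC3=O | intermediate (key-step product)
19 | (1R,2R,5S,8R)-1,5-dimethyl-8-[2-(2-methyl-1,3-dioxolan-2-yl)ethyl]-6-oxabicyclo[3.2.1]octan-2-ol | CC1(OCCO1)CC[C@@H]2[C@]3(C)CO[C@@]2(C)CC[C@H]3O | intermediate (not isolated)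
20 | 4-[(1R,2R,5S,8R)-2-hydroxy-1,5-dimethyl-6-oxabicyclo[3.2.1]octan-8-yl]butan-2-one | CC(=O)CC[C@@H]1[C@]2(C)CO[C@@]1(C)CC[C@H]2O | intermediate
21 | ethyl (2E)-5-[(1R,2R,5S,8R)-2-hydroxy-1,5-dimethyl-6-oxabicyclo[3.2.1]octan-8-yl]-3-methylpent-2-enoate | C/C(=C\C(=O)OCC)CC[C@@H]1[C@]2(C)CO[C@@]1(C)CC[C@H]2O | intermediate
22 | (1R,2R,5S,8R)-8-[(3E)-5-hydroxy-3-methylpent-3-en-1-yl]-1,5-dimethyl-6-oxabicyclo[3.2.1]octan-2-ol | C/C(=C\CO)CC[C@@H]1[C@]2(C)CO[C@@]1(C)CC[C@H]2O | intermediate
23 | umbelliferone (7-hydroxy-2H-chromen-2-one) | Oc1ccc2ccc(=O)oc2c1 | starting material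
24 | 7-{[(2E)-5-[(1R,2R,5S,8R)-2-hydroxy-1,5-dimethyl-6-oxabicyclo[3.2.1]octan-8-yl]-3-methylpent-2-en-1-yl]oxy}-2H-chromen-2-one | C/C(=C\COc1ccc2ccc(=O)oc2c1)CC[C@@H]1[C@]2(C)CO[C@@]1(C)CC[C@H]2O | target

Total step count: 18. Longest linear sequence: 17 steps (steps 1 to 8 and 10 to 18); step 9 is a one-step side branch.

Steps most likely to fail

Step 14. Hydrogen atom transfer may go to the enone instead of the enol ether, or the α-oxy radical may be oxidized to the oxocarbenium ion and captured by ethanol before it cyclizes, so that reduction or solvolysis replaces ring closure. The fallback generates the same C5 radical by tin-mediated group transfer and sets out from 15. Acid-catalysed Markovnikov addition of PhSeH (cat. PPTS, CH2Cl2, 0 °C) should give the selenoketal silyl ether tert-butyl(dimethyl){1-[(3R,4R)-3,5-dimethyl-4-[2-(2-methyl-1,3-dioxolan-2-yl)ethyl]-5-(phenylselanyl)oxolan-3-yl]prop-2-en-1-yloxy}silane F1. Desilylation with Bu4NF gives the selenoketal alcohol 1-[(3R,4R)-3,5-dimethyl-4-[2-(2-methyl-1,3-dioxolan-2-yl)ethyl]-5-(phenylselanyl)oxolan-3-yl]prop-2-en-1-ol F2, and Parikh–Doering oxidation gives the selenoketal enone 1-[(3R,4R)-3,5-dimethyl-4-[2-(2-methyl-1,3-dioxolan-2-yl)ethyl]-5-(phenylselanyl)oxolan-3-yl]prop-2-en-1-one F3. Slow addition of Bu3SnH with AIBN in benzene at 80 °C then abstracts the selenium group, and the same 6-endo radical conjugate addition returns to the route at 18.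

Step 10. The hindered enolate next to a quaternary carbon may react slowly with the unactivated iodide, so that elimination of HI from the electrophile and loss of facial selectivity on warming compete. The fallback replaces alkylation by conjugate addition and sets out from 11. Enolization with LiN(iPr)2 and trapping with Me3SiCl should give the ketene silyl acetal tert-butyl(dimethyl){1-[(3R)-3-methyl-5-(trimethylsilyloxy)-2,3-dihydrofuran-3-yl]prop-2-en-1-yloxy}silane F4. Mukaiyama–Michael addition to methyl vinyl ketone (cat. Sc(OTf)3, CH2Cl2, −78 °C), again anti to the silyloxyallyl group, gives the keto lactone (3R,4R)-4-[1-(tert-butyldimethylsilyloxy)prop-2-en-1-yl]-4-methyl-3-(3-oxobutyl)oxolan-2-one F5. Ketalization with ethylene glycol and PPTS in benzene with water removal returns to the route at 14.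

Step 3. The enzyme may discriminate poorly between the methyl and allyl groups at the prochiral carbon, and acyl migration in the monoester may erode what selectivity there is. The fallback sets the centre by classical resolution and sets out from 3. Half-saponification (1 equiv KOH, EtOH) should give the racemic half-ester 2-(ethoxycarbonyl)-2-methylpent-4-enoic acid F6. Crystallization of its salt with one enantiomer of 1-phenylethylamine, followed by acidification, gives the resolved half-ester (2S)-2-(ethoxycarbonyl)-2-methylpent-4-enoic acid F7. LiBH4 reduces the ester of the lithium carboxylate to the hydroxy acid (2R)-2-(hydroxymethyl)-2-methylpent-4-enoic acid F8. Ozonolysis with PPh3 work-up gives the lactol acid (3R)-5-hydroxy-3-methyloxolane-3-carboxylic acid F9, which TEMPO/PhI(OAc)2 oxidizes to the lactone acid (3R)-3-methyl-5-oxooxolane-3-carboxylic acid F10. In this series the two oxygenated arms differ in oxidation level throughout, so no degenerate acyl transfer is possible. Chemoselective reduction of the carboxylic acid with BH3·SMe2 (THF, 0 °C) returns to the route at 8.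

Further compounds
F1 | step 14 | tert-butyl(dimethyl){1-[(3R,4R)-3,5-dimethyl-4-[2-(2-methyl-1,3-dioxolan-2-yl)ethyl]-5-(phenylselanyl)oxolan-3-yl]prop-2-en-1-yloxy}silane | CC1([Se]c2ccccc2)OC[C@](C)(C(O[Si](C)(C)C(C)(C)C)C=C)[C@H]1CCC3(C)OCCO3
F2 | step 14 | 1-[(3R,4R)-3,5-dimethyl-4-[2-(2-methyl-1,3-dioxolan-2-yl)ethyl]-5-(phenylselanyl)oxolan-3-yl]prop-2-en-1-ol | CC1([Se]c2ccccc2)OC[C@](C)(C(O)C=C)[C@H]1CCC3(C)OCCO3
F3 | step 14 | 1-[(3R,4R)-3,5-dimethyl-4-[2-(2-methyl-1,3-dioxolan-2-yl)ethyl]-5-(phenylselanyl)oxolan-3-yl]prop-2-en-1-one | CC1([Se]c2ccccc2)OC[C@](C)(C(=O)C=C)[C@H]1CCC3(C)OCCO3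
F4 | step 10 | tert-butyl(dimethyl){1-[(3R)-3-methyl-5-(trimethylsilyloxy)-2,3-dihydrofuran-3-yl]prop-2-en-1-yloxy}silane | C[Si](C)(C)OC1=C[C@@](C)(C(O[Si](C)(C)C(C)(C)C)C=C)CO1
F5 | step 10 | (3R,4R)-4-[1-(tert-butyldimethylsilyloxy)prop-2-en-1-yl]-4-methyl-3-(3-oxobutyl)oxolan-2-one | O=C1OC[C@](C)(C(O[Si](C)(C)C(C)(C)C)C=C)[C@H]1CCC(C)=O
F6 | step 3 | 2-(ethoxycarbonyl)-2-methylpent-4-enoic acid (racemic) | C=CCC(C)(C(=O)O)C(=O)OCC
F7 | step 3 | (2S)-2-(ethoxycarbonyl)-2-methylpent-4-enoic acid | C=CC[C@](C(=O)O)(C)C(=O)OCC
F8 | step 3 | (2R)-2-(hydroxymethyl)-2-methylpent-4-enoic acid | C=CC[C@](C(=O)O)(C)CO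
F9 | step 3 | (3R)-5-hydroxy-3-methyloxolane-3-carboxylic acid (lactol, both anomers) | OC1C[C@@](C)(C(=O)O)CO1
F10 | step 3 | (3R)-3-methyl-5-oxooxolane-3-carboxylic acid | O=C1C[C@@](C)(C(=O)O)CO1
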